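The numbers in the tables were generated by integration on assumed constants.

Late in the violet run the readings have stopped moving: at 30.0 h starting material stands at 62% and target at 39%, and late in the green run, at 60.0 h, they stand at 59% and 43%. So I reckon from what stays behind and not from what is made.

in all of them: free catalyst 5.1 mM
- ochre: starting material 0.20 M; coupling partner 0.312 M; temperature −10 °C; run made earlier
- violet: starting material 0.78 M; coupling partner 0.312 M; temperature 10 °C; run made earlier
- green: starting material 0.39 M; coupling partner 0.16 M; temperature −10 °C; run made earlier
- gamma: starting material 0.39 M; coupling partner 0.312 M; temperature 5 °C; time 30 h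
- zeta: starting material 0.39 M; coupling partner 0.312 M; temperature 15 °C; time 30 h

| run | time / h | target / % | starting material / % | over-reaction product / % | catalyst intermediate D / % |
|---|---|---|---|---|---|
| ochre | 5.00 | 14 | 87 | 2 | 2 |
| ochre | 8.00 | 18 | 76 | 1 | 0 |
| ochre | 12.0 | 28 | 68 | 1 | 0 |
| ochre | 15.0 | 43 | 58 | 2 | 2 |
| ochre | 25.0 | 61 | 35 | 0 | 1 |
| ochre | 40.0 | 84 | 13 | 2 | 0 |
| ochre | 60.0 | 94 | 5 | 8 | 0 |
| violet | 4.00 | 37 | 59 | 4 | 0 |
| violet | 8.00 | 38 | 63 | 0 | 0 |
| violet | 12.0 | 39 | 54 | 0 | 0 |
| violet | 15.0 | 40 | 61 | 0 | 0 |
| violet | 20.0 | 40 | 63 | 0 | 3 |
| violet | 25.0 | 40 | 63 | 0 | 0 |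
| violet | 30.0 | 39 | 62 | 1 | 3 |
| green | 12.0 | 22 | 81 | 0 | 1 |
| green | 25.0 | 36 | 60 | 2 | 1 |
| green | 40.0 | 41 | 58 | 0 | 4 |
| green | 48.0 | 42 | 60 | 0 | 0 |
| green | 60.0 | 43 | 59 | 3 | 0 |

(scatter of a reading: 2 percentage points)

- a reading or a percentage of target counts all its forms, free or not

- which of these there is most of at the end, counted by the starting material in it, gamma (over-reaction product / starting material / target / catalyst intermediate D)
- which of these there is most of at the end, counted by the starting material in it, zeta (over-reaction product / starting material / target / catalyst intermediate D)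
- amount of the one of these that there is most of at the end, in percent of the starting material charged, gamma
- amount of the one of these that there is most of at the end, in percent of the starting material charged, zeta

For gamma and zeta one minus the ratio of charges, coupling partner over starting material, is 20.0%, and this I call the leftover share: the part of the starting material that finds no partner if the two react one to one. The same subtraction gives 60.0% for violet and 59.0% for green, each within the scatter of 2 percentage points of those late readings.

In the first instants of gamma the catalyst charge is 1.31% of the starting material, against that scatter of 2 points, so I read nothing into the catalyst intermediate D columns.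

For the middle I reckon with a steady consumption. The ochre run at −10 °C loses 0.00423 M h⁻¹ of starting material between 5.00 h and 40.0 h, while the violet run at 10 °C has made 0.0722 M h⁻¹ of target on average by 4.00 h. Their geometric mean, 0.0175 M h⁻¹, is my cautious rate for gamma, which at 5 °C lies above the midpoint of those temperatures. At that rate the coupling partner in gamma lasts 17.9 h, less than the 30 h asked, and zeta is warmer still.

I expect the end of gamma when the coupling partner reaches zero with starting material still there, since its charge of 0.312 M is less than the 0.39 M of starting material, which makes it the limiting reagent, and the ceiling on target that I reckon is then 80.0%. What is about to matter is the over-reaction product, which in the ochre run reads 8% at 60.0 h. I commit to starting material near 20.0% and target just under that ceiling, alike in gamma and zeta.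

The forecast gives target in gamma and target in zeta, at 77% and 75%, on the ground that “the coupling partner is the limiting reagent, consumed one to one”; it parts from me in setting zeta lower.

The simulation gives target at 77.7% in gamma and 77.7% in zeta, with starting material in each at 21.2% against my 20.0%, a gap of 1.2 points beside 1.16% of over-reaction product.

    coupling partner + free catalyst ⇌ catalyst intermediate A (K = 21.0 L mol⁻¹, k = 1400 L mol⁻¹ h⁻¹, Ea = 58.0 kJ mol⁻¹, ΔH = −23.0 kJ mol⁻¹)
    catalyst intermediate A ⇌ catalyst intermediate B (K = 67.0, k = 27.0 h⁻¹, Ea = 85.0 kJ mol⁻¹, ΔH = −90.0 kJ mol⁻¹)
    starting material + catalyst intermediate B → catalyst intermediate C (k = 77.0 L mol⁻¹ h⁻¹, Ea = 51.0 kJ mol⁻¹)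
    catalyst intermediate C → catalyst intermediate D (k = 30.0 h⁻¹, Ea = 84.0 kJ mol⁻¹)
    catalyst intermediate D → free catalyst + target (k = 670 h⁻¹, Ea = 68.0 kJ mol⁻¹)
    crystals ⇌ target, rate k6*(cs6 - [target]) while solid is left; crystals form when [target] > cs6 (solubility = 0.230 M, k = 7.00 h⁻¹)
    coupling partner + target → over-reaction product (k = 0.0320 L mol⁻¹ h⁻¹, Ea = 63.0 kJ mol⁻¹)
    (constants at 5 °C)

The neighbouring flask is gamma with 0.53 M of coupling partner, 1.36 equiv, and there the same subtraction gives −35.9%, below zero, which points to starting material as the one to run out. At 30.0 h that flask holds 0.011% of its starting material, 91.6% of target, 8.40% of over-reaction product and 19% of its coupling partner's own charge.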